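**Retrosynthetic overview**
1. Target 29 ⇐ invertive bromination of cis-chlorohydrin 28 (C3'–Br) ⇐ OH-directed hydrogenation of cyclohexenol 27 (sets C1') ⇐ oxidation/Luche reduction of 25 (sets C3'–OH cis to Cl).
2. Cyclohexene 25 ⇐ ring-closing metathesis of diene 24 ⇐ indium-mediated carbonyl allylation (key C2'–C3' bond) of α-chloro aldehyde 22 with allyl chloride 13.
3. 22 (C4' tertiary chloride) ⇐ Sharpless epoxidation, chloride opening with inversion, glycol cleavage of dienol 19.
4. 13 ⇐ bromo-oxane methyl ketone 11 ⇐ bromoetherification of tertiary alcohol 9; C6 comes from (S)-lactic acid by Seebach alkylation.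
5. Ring order: oxane first (step 7), cyclohexane second (step 18).

Assumption: the target is exactly the stereoisomer of the given SMILES, (3S,6R)-oxane and (1'R,3'R,4'R)-cyclohexyl; locants are oxane O1, C2(Me2), C3(Br), C6 and cyclohexane C1' (on C6), C3' (Br), C4' (Cl, Me).

**Route**

Step 1
Reactants: 1 (S)-lactic acid
Product: 2 (2S,5S)-2-tert-butyl-5-methyl-1,3-dioxolan-4-one
Conditions: pivalaldehyde, cat. p-TsOH, cat. H2SO4, pentane, reflux (Dean–Stark); recrystallise Et2O/pentane, −78 °C (cis ≥ 96:4)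
Reagents that add atoms: pivalaldehyde, CC(C)(C)C=O
Why: Acid-catalysed acetalisation (Seebach self-regeneration of stereocentres) gives the thermodynamic cis acetal, whose new acetal carbon stores the lactate chirality.

Step 2
Reactants: 3 5-bromo-2-methylpent-2-ene
Product: 4 5-iodo-2-methylpent-2-ene
Conditions: NaI, acetone, reflux
Reagents that add atoms: sodium iodide, [Na+].[I-]
Why: Finkelstein SN2 exchange driven by NaBr precipitation gives the iodide needed to alkylate a hindered enolate.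

Step 3
Reactants: 2 (2S,5S)-2-tert-butyl-5-methyl-1,3-dioxolan-4-one; 4 5-iodo-2-methylpent-2-ene
Product: 6 (2S,5R)-2-tert-butyl-5-methyl-5-(4-methylpent-3-en-1-yl)-1,3-dioxolan-4-one, via lithium enolate 5 (not isolated)
Conditions: LDA, THF, −78 °C; then 4, DMPU, −78 → −30 °C
Reagents that add atoms: none
Why: Seebach enolate alkylation: the iodide enters anti to tert-butyl, so the homoprenyl group replaces H with net retention and sets the quaternary C6 centre.

Step 4
Reactants: 6 (2S,5R)-2-tert-butyl-5-methyl-5-(4-methylpent-3-en-1-yl)-1,3-dioxolan-4-one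
Product: 7 (2R)-2-hydroxy-N-methoxy-N,2,6-trimethylhept-5-enamide
Conditions: MeNH(OMe)·HCl, i-PrMgCl, THF, −20 → 0 °C
Reagents that add atoms: N,O-dimethylhydroxylamine hydrochloride, CNOC.Cl
Why: Aminolysis of the dioxolanone by the magnesium amide (Weinreb amide formation) releases pivalaldehyde without touching the quaternary centre.

Step 5
Reactants: 7 (2R)-2-hydroxy-N-methoxy-N,2,6-trimethylhept-5-enamide
Product: 8 (3R)-3-hydroxy-3,7-dimethyloct-6-en-2-one
Conditions: MeMgBr (3 equiv), THF, 0 °C; aq. NH4Cl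
Reagents that add atoms: methylmagnesium bromide, C[Mg]Br
Why: Weinreb ketone synthesis: the chelated tetrahedral intermediate stops at single addition.

Step 6
Reactants: 8 (3R)-3-hydroxy-3,7-dimethyloct-6-en-2-one
Product: 9 (2R)-6-methyl-2-(2-methyl-1,3-dioxolan-2-yl)hept-5-en-2-ol
Conditions: ethylene glycol, HC(OMe)3, p-TsOH (2 mol%), CH2Cl2, rt
Reagents that add atoms: ethylene glycol, OCCO
Why: Orthoformate-driven ketalisation turns the flat acetyl group into a bulky quaternary dioxolanyl group that will steer the next cyclisation; C6 is untouched.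

Step 7
Reactants: 9 (2R)-6-methyl-2-(2-methyl-1,3-dioxolan-2-yl)hept-5-en-2-ol
Product: 10 (3S,6R)-3-bromo-2,2,6-trimethyl-6-(2-methyl-1,3-dioxolan-2-yl)oxane
Conditions: NBS, NaHCO3, CH2Cl2, 0 °C, dark
Reagents that add atoms: N-bromosuccinimide, O=C1CCC(=O)N1Br
Why: Bromoetherification (6-endo Markovnikov capture of the bromonium ion by the tertiary OH) through a chair transition state with the dioxolanyl group equatorial; anti addition places Br equatorial and sets C3 as S.

Step 8
Reactants: 10 (3S,6R)-3-bromo-2,2,6-trimethyl-6-(2-methyl-1,3-dioxolan-2-yl)oxane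
Product: 11 1-[(2R,5S)-5-bromo-2,6,6-trimethyloxan-2-yl]ethan-1-one
Conditions: 2 M HCl, THF, 40 °C
Reagents that add atoms: water, O
Why: Acid-catalysed ketal hydrolysis; the equatorial secondary bromide and the ether are inert.

Step 9
Reactants: 11 1-[(2R,5S)-5-bromo-2,6,6-trimethyloxan-2-yl]ethan-1-one
Product: 12 (3S,6R)-3-bromo-2,2,6-trimethyl-6-(prop-1-en-2-yl)oxane
Conditions: Ph3PCH3Br, KOt-Bu, THF, 0 → 45 °C
Reagents that add atoms: methyltriphenylphosphonium bromide, C[P+](c1ccccc1)(c1ccccc1)c1ccccc1.[Br-]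
Why: Wittig methylenation; the equatorial bromide has no anti-periplanar H, so E2 does not compete.

Step 10
Reactants: 12 (3S,6R)-3-bromo-2,2,6-trimethyl-6-(prop-1-en-2-yl)oxane
Product: 13 (3S,6R)-3-bromo-6-(3-chloroprop-1-en-2-yl)-2,2,6-trimethyloxane
Conditions: NCS, PhSeCl (10 mol%), CH2Cl2, rt
Reagents that add atoms: N-chlorosuccinimide, O=C1CCC(=O)N1Cl
Why: Selenium-catalysed ene-type allylic chlorination (Hori–Sharpless); the methyl group carries the only allylic hydrogens, so a single allyl chloride forms.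

Step 11
Reactants: 14 prop-2-yn-1-ol; 15 allyl bromide
Product: 16 hex-5-en-2-yn-1-ol
Conditions: CuI (10 mol%), NaI (cat.), K2CO3, DMF, rt
Reagents that add atoms: none
Why: Copper-catalysed coupling of the terminal alkyne (copper acetylide) with the allyl halide gives the skipped enyne.

Step 12
Reactants: 16 hex-5-en-2-yn-1-ol
Product: 18 (2Z)-3-iodohexa-2,5-dien-1-ol, via cyclic alkenylalanate 17 (not isolated)
Conditions: Red-Al, Et2O, 0 °C → rt; then I2, THF, −78 → 0 °C
Reagents that add atoms: iodine, II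
Why: Alkoxide-directed trans-hydroalumination places Al on C3 cis to CH2O, and iodinolysis with retention gives the Z-iodide.

Step 13
Reactants: 18 (2Z)-3-iodohexa-2,5-dien-1-ol
Product: 19 (2E)-3-methylhexa-2,5-dien-1-ol
Conditions: Me2CuLi (4 equiv, from MeLi and CuI), Et2O, 0 °C
Reagents that add atoms: lithium dimethylcuprate, [Li+].C[Cu-]C
Why: Cuprate cross-coupling of the alkenyl iodide proceeds with retention, giving the E trisubstituted allylic alcohol.

Step 14
Reactants: 19 (2E)-3-methylhexa-2,5-dien-1-ol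
Product: 20 [(2S,3S)-3-methyl-3-(prop-2-en-1-yl)oxiran-2-yl]methanol
Conditions: Ti(Oi-Pr)4 (5 mol%), L-(+)-DET (6 mol%), t-BuOOH, 4 Å MS, CH2Cl2, −20 °C
Reagents that add atoms: tert-butyl hydroperoxide, CC(C)(C)OO
Why: Sharpless asymmetric epoxidation of the allylic alkene only; L-(+)-tartrate gives the (2S,3S)-epoxide, as with geraniol.

Step 15
Reactants: 20 [(2S,3S)-3-methyl-3-(prop-2-en-1-yl)oxiran-2-yl]methanol
Product: 21 (2S,3R)-3-chloro-3-methylhex-5-ene-1,2-diol
Conditions: ClTi(Oi-Pr)3, CH2Cl2, 0 °C → rt; aq. tartaric acid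
Reagents that add atoms: chlorotitanium triisopropoxide, CC(C)O[Ti](Cl)(OC(C)C)OC(C)C
Why: Titanium-chelated opening of the 2,3-epoxy alcohol by chloride at the tertiary C3 with inversion sets the future C4' tertiary chloride as R.

Step 16
Reactants: 21 (2S,3R)-3-chloro-3-methylhex-5-ene-1,2-diol
Product: 22 (2R)-2-chloro-2-methylpent-4-enal
Conditions: NaIO4, Et2O/H2O, 0 °C → rt; dried ethereal solution used directly
Reagents that add atoms: none
Why: Malaprade glycol cleavage; the quaternary α-carbon cannot enolise, so the chloride centre is configurationally safe.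

Step 17
Reactants: 13 (3S,6R)-3-bromo-6-(3-chloroprop-1-en-2-yl)-2,2,6-trimethyloxane; 22 (2R)-2-chloro-2-methylpent-4-enal
Product: 24 (4RS,5R)-2-[(2R,5S)-5-bromo-2,6,6-trimethyloxan-2-yl]-5-chloro-5-methylocta-1,7-dien-4-ol, via allylindium dichloride 23 (not isolated)
Conditions: In powder, NaI (cat.), DMF, rt
Reagents that add atoms: none
Why: Barbier-type indium-mediated carbonyl allylation joins the two fragments under neutral conditions that spare both halides; the new carbinol forms as an epimer mixture that is corrected in step 19.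

Step 18
Reactants: 24 (4RS,5R)-2-[(2R,5S)-5-bromo-2,6,6-trimethyloxan-2-yl]-5-chloro-5-methylocta-1,7-dien-4-ol
Product: 25 (1RS,6R)-3-[(2R,5S)-5-bromo-2,6,6-trimethyloxan-2-yl]-6-chloro-6-methylcyclohex-3-en-1-ol
Conditions: Hoveyda–Grubbs II (5 mol%), toluene (5 mM), 80 °C
Reagents that add atoms: none
Why: Ring-closing metathesis starts at the monosubstituted alkene and closes on the 1,1-disubstituted one to give the trisubstituted cyclohexene, driven by loss of ethylene.

Step 19
Reactants: 25 (1RS,6R)-3-[(2R,5S)-5-bromo-2,6,6-trimethyloxan-2-yl]-6-chloro-6-methylcyclohex-3-en-1-ol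
Product: 27 (1S,6R)-3-[(2R,5S)-5-bromo-2,6,6-trimethyloxan-2-yl]-6-chloro-6-methylcyclohex-3-en-1-ol, via cyclohexenone 26 (not isolated)
Conditions: DMP, NaHCO3, CH2Cl2, 0 °C; filter, concentrate cold; then NaBH4, CeCl3·7H2O, MeOH, −78 °C
Reagents that add atoms: none
Why: Dess–Martin oxidation erases the carbinol centre and Luche reduction delivers hydride anti to the pseudo-axial C–Cl bond (Felkin–Anh/Cornforth), giving the cis-chlorohydrin (1S).

Step 20
Reactants: 27 (1S,6R)-3-[(2R,5S)-5-bromo-2,6,6-trimethyloxan-2-yl]-6-chloro-6-methylcyclohex-3-en-1-ol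
Product: 28 (1S,2R,5R)-5-[(2R,5S)-5-bromo-2,6,6-trimethyloxan-2-yl]-2-chloro-2-methylcyclohexan-1-ol
Conditions: [Ir(cod)(PCy3)(py)]PF6 (5–10 mol%), H2 (1 atm), CH2Cl2, rt
Reagents that add atoms: none
Why: Hydroxyl-directed hydrogenation (Crabtree catalyst) adds H to C1' from the face of the homoallylic OH, so the oxanyl group ends trans to OH and C1' is set as R.

Step 21
Reactants: 28 (1S,2R,5R)-5-[(2R,5S)-5-bromo-2,6,6-trimethyloxan-2-yl]-2-chloro-2-methylcyclohexan-1-ol
Product: 29 deoxycaespitol, (3S,6R)-3-bromo-6-[(1R,3R,4R)-3-bromo-4-chloro-4-methylcyclohexyl]-2,2,6-trimethyloxane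
Conditions: CBr4, P(n-Oct)3, toluene, 70 °C
Reagents that add atoms: carbon tetrabromide, BrC(Br)(Br)Br
Why: Appel bromination: SN2 displacement of the axial alkoxyphosphonium by bromide inverts C3', giving the equatorial bromide trans to chlorine (the gauche cis-chlorine cannot participate).

**Compound list**
1 | (S)-lactic acid | C[C@H](O)C(=O)O | starting material
2 | (2S,5S)-2-tert-butyl-5-methyl-1,3-dioxolan-4-one | C[C@@H]1O[C@H](C(C)(C)C)OC1=O | intermediate
3 | 5-bromo-2-methylpent-2-ene | CC(C)=CCCBr | starting material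
4 | 5-iodo-2-methylpent-2-ene | CC(C)=CCCI | intermediate
5 | lithium (2S)-2-tert-butyl-5-methyl-1,3-dioxol-4-olate (enolate of 2) | [Li+].CC1=C([O-])O[C@@H](C(C)(C)C)O1 | intermediate
6 | (2S,5R)-2-tert-butyl-5-methyl-5-(4-methylpent-3-en-1-yl)-1,3-dioxolan-4-one | C[C@]1(CCC=C(C)C)O[C@H](C(C)(C)C)OC1=O | intermediate
7 | (2R)-2-hydroxy-N-methoxy-N,2,6-trimethylhept-5-enamide | C[C@](CCC=C(C)C)(O)C(=O)N(C)OC | intermediate
8 | (3R)-3-hydroxy-3,7-dimethyloct-6-en-2-one | C[C@](CCC=C(C)C)(O)C(C)=O | intermediate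
9 | (2R)-6-methyl-2-(2-methyl-1,3-dioxolan-2-yl)hept-5-en-2-ol | C[C@](CCC=C(C)C)(O)C1(C)OCCO1 | intermediate
10 | (3S,6R)-3-bromo-2,2,6-trimethyl-6-(2-methyl-1,3-dioxolan-2-yl)oxane | CC1(C)O[C@@](C)(C2(C)OCCO2)CC[C@@H]1Br | intermediate
11 | 1-[(2R,5S)-5-bromo-2,6,6-trimethyloxan-2-yl]ethan-1-one | CC1(C)O[C@@](C)(C(C)=O)CC[C@@H]1Br | intermediate
12 | (3S,6R)-3-bromo-2,2,6-trimethyl-6-(prop-1-en-2-yl)oxane | CC1(C)O[C@@](C)(C(C)=C)CC[C@@H]1Br | intermediate
13 | (3S,6R)-3-bromo-6-(3-chloroprop-1-en-2-yl)-2,2,6-trimethyloxane | CC1(C)O[C@@](C)(C(=C)CCl)CC[C@@H]1Br | intermediate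
14 | prop-2-yn-1-ol | C#CCO | starting material
15 | allyl bromide | C=CCBr | starting material
16 | hex-5-en-2-yn-1-ol | C=CCC#CCO | intermediate
17 | sodium 2,2-bis(2-methoxyethoxy)-3-(prop-2-en-1-yl)-2,5-dihydro-1,2-oxaluminol-2-uide (cyclic alkenylalanate) | [Na+].C=CCC1=CCO[Al-]1(OCCOC)OCCOC | intermediate
18 | (2Z)-3-iodohexa-2,5-dien-1-ol | OC/C=C(\I)CC=C | intermediate
19 | (2E)-3-methylhexa-2,5-dien-1-ol | C=CC/C(C)=C/CO | intermediate
20 | [(2S,3S)-3-methyl-3-(prop-2-en-1-yl)oxiran-2-yl]methanol | C=CC[C@]1(C)O[C@H]1CO | intermediate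
21 | (2S,3R)-3-chloro-3-methylhex-5-ene-1,2-diol | C=CC[C@@](C)(Cl)[C@@H](O)CO | intermediate
22 | (2R)-2-chloro-2-methylpent-4-enal | C=CC[C@@](C)(Cl)C=O | intermediate
23 | {2-[(2R,5S)-5-bromo-2,6,6-trimethyloxan-2-yl]prop-2-en-1-yl}indium dichloride | CC1(C)O[C@@](C)(C(=C)C[In](Cl)Cl)CC[C@@H]1Br | intermediate
24 | (4RS,5R)-2-[(2R,5S)-5-bromo-2,6,6-trimethyloxan-2-yl]-5-chloro-5-methylocta-1,7-dien-4-ol | CC1(C)O[C@@](C)(C(=C)CC(O)[C@](C)(Cl)CC=C)CC[C@@H]1Br | intermediate
25 | (1RS,6R)-3-[(2R,5S)-5-bromo-2,6,6-trimethyloxan-2-yl]-6-chloro-6-methylcyclohex-3-en-1-ol | CC1(C)O[C@@](C)(C2=CC[C@@](C)(Cl)C(O)C2)CC[C@@H]1Br | intermediate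
26 | (6R)-3-[(2R,5S)-5-bromo-2,6,6-trimethyloxan-2-yl]-6-chloro-6-methylcyclohex-3-en-1-one | CC1(C)O[C@@](C)(C2=CC[C@@](C)(Cl)C(=O)C2)CC[C@@H]1Br | intermediate
27 | (1S,6R)-3-[(2R,5S)-5-bromo-2,6,6-trimethyloxan-2-yl]-6-chloro-6-methylcyclohex-3-en-1-ol | CC1(C)O[C@@](C)(C2=CC[C@@](C)(Cl)[C@@H](O)C2)CC[C@@H]1Br | intermediate
28 | (1S,2R,5R)-5-[(2R,5S)-5-bromo-2,6,6-trimethyloxan-2-yl]-2-chloro-2-methylcyclohexan-1-ol | CC1(C)O[C@@](C)([C@@H]2CC[C@@](C)(Cl)[C@@H](O)C2)CC[C@@H]1Br | intermediate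
29 | deoxycaespitol, (3S,6R)-3-bromo-6-[(1R,3R,4R)-3-bromo-4-chloro-4-methylcyclohexyl]-2,2,6-trimethyloxane | CC1(C)O[C@@](C)([C@@H]2CC[C@@](C)(Cl)[C@H](Br)C2)CC[C@@H]1Br | target

**Totals**
Total step count: 21. Longest linear sequence: 14 steps (1, 3–10, 17–21).

**Three steps most likely to fail**

Step 7 (bromoetherification). The risks are 5-exo closure to tetrahydrofurans and the C3 epimer; the dioxolanyl group is there to bias the chair, but the ratio is an expectation, not a precedent. The fallback sets out from 9: mercuricyclisation with Hg(OCOCF3)2 in MeNO2 at −20 °C, which is Markovnikov-selective and reversible, followed by aqueous KBr gives the equatorial organomercury bromide F1. Brominative demercuration with retention (Br2, LiBr, pyridine, O2) then returns to the route at 10.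

Step 19 (oxidation and Luche reduction). The β,γ-enone 26 can slip into conjugation and the hydride facial selectivity rests on substrate control. The fallback sets out from 25: oxidise with DMP and then treat with DBU to drive the isomerisation fully to the conjugated enone F2. Reduce F2 under Luche conditions, or with the matched enantiomer of the Me-CBS catalyst for reagent control, to the allylic alcohol F3. Its allylic hydroxyl directs the Crabtree hydrogenation equally well, and the route is rejoined at 28.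

Step 21 (Appel bromination). C3' is neopentyl-like (next to the quaternary C4'), so elimination towards C2' or methyl migration may compete with SN2. The fallback sets out from 28: convert it at −40 °C (Tf2O, pyridine, CH2Cl2) into the triflate F4 and displace with n-Bu4NBr in toluene at −20 °C → rt, an SN2 on a much better leaving group at low temperature, returning to the route at 29.

**Further compounds**
F1 | step 7 | bromo[(3S,6R)-2,2,6-trimethyl-6-(2-methyl-1,3-dioxolan-2-yl)oxan-3-yl]mercury | CC1(C)O[C@@](C)(C2(C)OCCO2)CC[C@@H]1[Hg]Br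
F2 | step 19 | (6R)-3-[(2R,5S)-5-bromo-2,6,6-trimethyloxan-2-yl]-6-chloro-6-methylcyclohex-2-en-1-one | CC1(C)O[C@@](C)(C2=CC(=O)[C@](C)(Cl)CC2)CC[C@@H]1Br
F3 | step 19 | (1S,6R)-3-[(2R,5S)-5-bromo-2,6,6-trimethyloxan-2-yl]-6-chloro-6-methylcyclohex-2-en-1-ol | CC1(C)O[C@@](C)(C2=C[C@H](O)[C@](C)(Cl)CC2)CC[C@@H]1Br
F4 | step 21 | (1S,2R,5R)-5-[(2R,5S)-5-bromo-2,6,6-trimethyloxan-2-yl]-2-chloro-2-methylcyclohexyl trifluoromethanesulfonate | CC1(C)O[C@@](C)([C@@H]2CC[C@@](C)(Cl)[C@@H](OS(=O)(=O)C(F)(F)F)C2)CC[C@@H]1Br
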